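**Retrosynthetic overview**

- Ring C (the cyclohexenyl unit; C1 benzylic CH, C2 vinylic CH, C3 C–CH3, C4 and C5 CH2, C6 CH–iPr) is cut across C1–C2 and C5–C6. This gives an (E)-aryl–CH=CH–iPr two-carbon unit and a 2-methylbutadiene four-carbon unit, joined by an intramolecular [4+2] cycloaddition.
- Enabling feature: the phenolic oxygen of ring A is ortho to the carbon that carries ring C and 1,5 to C2 (O–C(ar)–C(ar)–C1–C2). One SiMe2 group can therefore bridge O and the diene terminus C2, which makes the cycloaddition intramolecular, fixes its regiochemistry and leaves C2 as an allylsilane.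
- After the key step, protodesilylation in the SE2′ sense removes silicon from C2, moves the double bond from C3=C4 to C2=C3 and frees the ring A phenol; fluoride then frees the ring B phenol.
- The triene comes from magnolol by mono-silylation, ortho-bromination, Suzuki coupling with an (E)-alkenylboronate, and O-silylation with a dienylchlorosilane made from (E)-3-iodo-2-methylprop-2-en-1-ol.
- Ring order: rings A and B arrive intact in magnolol; ring C and the temporary oxasiline ring close together in the key step; the oxasiline ring is opened one step later.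

Key step: step 9

Assumption: (E)-3-iodo-2-methylprop-2-en-1-ol is taken as a catalogue compound (otherwise one step from propargyl alcohol by zirconium-catalysed carboalumination and iodination), and the sense of induction of the bisphosphine in step 9 has to be assigned on the first run.

**Route**

Step 1
Reactants: 1 magnolol (5,5'-diallylbiphenyl-2,2'-diol)
Product: 2 5,5'-diallyl-2'-[(triisopropylsilyl)oxy]biphenyl-2-ol
Conditions: i-Pr3SiCl (1.0 equiv), imidazole, DMF, 0 °C to rt
Reagents that add atoms: chlorotri(propan-2-yl)silane, CC(C)[Si](Cl)(C(C)C)C(C)C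
Why: O-silylation of one of the two equivalent phenols of the C2-symmetric diol should stop mainly at the mono-ether because the second hydroxyl becomes more hindered, and it marks ring A (free OH) against ring B for all later steps, with recovered 1 and bis-ether recycled.

Step 2
Reactants: 2 5,5'-diallyl-2'-[(triisopropylsilyl)oxy]biphenyl-2-ol
Product: 3 3-bromo-5,5'-diallyl-2'-[(triisopropylsilyl)oxy]biphenyl-2-ol
Conditions: NBS (1.0 equiv), i-Pr2NH (10 mol %), CH2Cl2, −40 to 0 °C, dark
Reagents that add atoms: N-bromosuccinimide, O=C1CCC(=O)N1Br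
Why: Amine-mediated ortho-bromination of a free phenol (electrophilic aromatic substitution) can only reach C3 of ring A, since its para and other ortho positions are substituted, the silyl ether ring is less activated, and the allyl groups should survive the nucleophile-free, non-radical conditions.

Step 3
Reactants: 4 3-methylbut-1-yne
Product: 5 (E)-4,4,5,5-tetramethyl-2-(3-methylbut-1-en-1-yl)-1,3,2-dioxaborolane
Conditions: pinacolborane (1.05 equiv), Cp2Zr(H)Cl (5 mol %), Et3N (10 mol %), neat, 60 °C
Reagents that add atoms: pinacolborane, CC1(C)OBOC1(C)C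
Why: Zirconium-catalysed syn hydroboration of a terminal alkyne puts boron on the terminal carbon and should give only the E-alkenylboronate.

Step 4
Reactants: 3 3-bromo-5,5'-diallyl-2'-[(triisopropylsilyl)oxy]biphenyl-2-ol; 5 (E)-4,4,5,5-tetramethyl-2-(3-methylbut-1-en-1-yl)-1,3,2-dioxaborolane
Product: 6 5,5'-diallyl-3-[(E)-3-methylbut-1-en-1-yl]-2'-[(triisopropylsilyl)oxy]biphenyl-2-ol
Conditions: Pd(OAc)2 (3 mol %), SPhos (6 mol %), K3PO4, toluene–H2O, 60 °C
Reagents that add atoms: none
Why: Suzuki–Miyaura coupling transfers the alkenyl group with retention of its E geometry, and the electron-rich biarylphosphine should couple the hindered ortho-bromophenol below the temperature at which zerovalent palladium would move the allyl double bonds.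

Step 5
Reactants: 7 (E)-3-iodo-2-methylprop-2-en-1-ol
Product: 8 (E)-3-iodo-2-methylprop-2-enal
Conditions: MnO2, CH2Cl2, rt
Reagents that add atoms: none
Why: MnO2 oxidises the allylic alcohol chemoselectively and leaves the vinyl iodide and the alkene geometry untouched.

Step 6
Reactants: 8 (E)-3-iodo-2-methylprop-2-enal
Product: 9 (E)-1-iodo-2-methylbuta-1,3-diene
Conditions: Ph3PCH3Br, KOt-Bu, Et2O, 0 °C to rt; kept as a pentane–Et2O solution
Reagents that add atoms: methyltriphenylphosphonium bromide, C[P+](c1ccccc1)(c1ccccc1)c1ccccc1.[Br-]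
Why: Wittig methylenation of the enal does not involve the trisubstituted iodoalkene, so its E geometry is carried into the diene.

Step 7
Reactants: 9 (E)-1-iodo-2-methylbuta-1,3-diene
Product: 11 (E)-chloro(dimethyl)(2-methylbuta-1,3-dien-1-yl)silane, via dienyllithium 10 (not isolated)
Conditions: t-BuLi (2 equiv), Et2O, −78 °C; then cannulated into Me2SiCl2 (4 equiv), −78 °C to rt; distilled
Reagents that add atoms: dichlorodimethylsilane, C[Si](C)(Cl)Cl
Why: Iodine–lithium exchange proceeds with retention of alkene geometry, and inverse addition of the dienyllithium to an excess of the dichlorosilane should stop at monosubstitution.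

Step 8
Reactants: 6 5,5'-diallyl-3-[(E)-3-methylbut-1-en-1-yl]-2'-[(triisopropylsilyl)oxy]biphenyl-2-ol; 11 (E)-chloro(dimethyl)(2-methylbuta-1,3-dien-1-yl)silane
Product: 12 {[5,5'-diallyl-3-[(E)-3-methylbut-1-en-1-yl]-2'-(triisopropylsilyloxy)biphenyl-2-yl]oxy}dimethyl[(E)-2-methylbuta-1,3-dien-1-yl]silane
Conditions: Et3N, DMAP (10 mol %), CH2Cl2, 0 °C to rt; pentane, filtration under argon, used crude
Reagents that add atoms: none
Why: DMAP-catalysed O-silylation of the ring A phenol by a small chlorodimethylsilane installs the O–Si link that holds the diene terminus next to the benzylic alkene carbon.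

Step 9
Reactants: 12 {[5,5'-diallyl-3-[(E)-3-methylbut-1-en-1-yl]-2'-(triisopropylsilyloxy)biphenyl-2-yl]oxy}dimethyl[(E)-2-methylbuta-1,3-dien-1-yl]silane
Product: 13 (10S,10aR)-2-allyl-4-[5-allyl-2-(triisopropylsilyloxy)phenyl]-6,6,7-trimethyl-10-(propan-2-yl)-6a,9,10,10a-tetrahydro-6H-dibenzo[c,e][1,2]oxasiline (either configuration at the silicon-bearing carbon C6a)
Conditions: [Rh(cod)Cl]2 (5 mol %), AgSbF6 (10 mol %), Me-DuPhos (11 mol %, whichever enantiomer leads to the 10S,10aR product), 4 Å sieves, ClCH2CH2Cl, 40 °C, 0.02 M
Reagents that add atoms: none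
Why: Proposed new method: a cationic monovalent rhodium–bisphosphine fragment should bind the silyl diene (eta-4) and the styrenyl alkene that the O–SiMe2 link holds beside it, join them by oxidative coupling (C5–C6 bond) to a sigma,pi-allyl trivalent rhodacycle, and close C1–C2 by reductive elimination, the closest known reaction type being the rhodium-catalysed intramolecular [4+2] cycloisomerisation of tethered dienes with unactivated alkenes or alkynes (enantioselective with chiral bisphosphines), with the thermal silicon-tethered intramolecular Diels–Alder reaction as its uncatalysed counterpart. Ring C closes as a formal [4+2] cycloaddition, suprafacial on both partners, and the six-membered oxasiline ring closes with it in the fused mode, since the two-atom O–Si link can bring the silicon-bearing diene terminus only to the benzylic alkene carbon. The trans relation of C1 and C6 is set by the E geometry of the alkene, which the metal pathway transfers faithfully; the absolute configuration of both is set by the alkene face that the chiral rhodium fragment selects, and the configuration at C2 does not matter because step 10 erases it. The step needs regioselectivity (C2 to C1, C5 to C6), which the tether enforces whatever the electronic bias of the silyl diene, and chemoselectivity for the internal styrenyl alkene over the two allyl groups, which only the tethered alkene can reach intramolecularly. Running at 40 °C keeps the uncatalysed racemic cycloaddition, which should need well above 150 °C, out of play.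

Step 10
Reactants: 13 (10S,10aR)-2-allyl-4-[5-allyl-2-(triisopropylsilyloxy)phenyl]-6,6,7-trimethyl-10-(propan-2-yl)-6a,9,10,10a-tetrahydro-6H-dibenzo[c,e][1,2]oxasiline
Product: 15 5,5'-diallyl-3-[(1S,6S)-3-methyl-6-(propan-2-yl)cyclohex-2-en-1-yl]-2'-[(triisopropylsilyl)oxy]biphenyl-2-ol, via silanol 14 (not isolated)
Conditions: TsOH·H2O (20 mol %), CH2Cl2–MeCN–H2O, 0 °C to rt
Reagents that add atoms: none
Why: Acid hydrolysis of the labile aryl–O–SiMe2 bond is followed by protodesilylation of the allylsilane in the SE2′ sense (proton to C4, tertiary cation at C3 stabilised by the beta-silicon, loss of silicon from C2), which should place the double bond at C2=C3 far faster than the acid can attack the product alkene, and touches neither C1 nor C6.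

Step 11
Reactants: 15 5,5'-diallyl-3-[(1S,6S)-3-methyl-6-(propan-2-yl)cyclohex-2-en-1-yl]-2'-[(triisopropylsilyl)oxy]biphenyl-2-ol
Product: 16 5,5'-diallyl-3-[(1S,6S)-3-methyl-6-(propan-2-yl)cyclohex-2-en-1-yl]biphenyl-2,2'-diol
Conditions: n-Bu4NF, THF, 0 °C; then H2O
Reagents that add atoms: none
Why: Fluoride cleaves the aryl triisopropylsilyl ether (Si–F bond formation) and frees the ring B phenol without touching the alkenes or the stereocentres.

**Compound list**

1 | magnolol, 5,5'-diallylbiphenyl-2,2'-diol | C=CCc1ccc(O)c(-c2cc(CC=C)ccc2O)c1 | starting material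
2 | 5,5'-diallyl-2'-[(triisopropylsilyl)oxy]biphenyl-2-ol | C=CCc1ccc(O[Si](C(C)C)(C(C)C)C(C)C)c(-c2cc(CC=C)ccc2O)c1 | intermediate
3 | 3-bromo-5,5'-diallyl-2'-[(triisopropylsilyl)oxy]biphenyl-2-ol | C=CCc1ccc(O[Si](C(C)C)(C(C)C)C(C)C)c(-c2cc(CC=C)cc(Br)c2O)c1 | intermediate
4 | 3-methylbut-1-yne | CC(C)C#C | starting material
5 | (E)-4,4,5,5-tetramethyl-2-(3-methylbut-1-en-1-yl)-1,3,2-dioxaborolane | CC(C)/C=C/B1OC(C)(C)C(C)(C)O1 | intermediate
6 | 5,5'-diallyl-3-[(E)-3-methylbut-1-en-1-yl]-2'-[(triisopropylsilyl)oxy]biphenyl-2-ol | C=CCc1ccc(O[Si](C(C)C)(C(C)C)C(C)C)c(-c2cc(CC=C)cc(/C=C/C(C)C)c2O)c1 | intermediate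
7 | (E)-3-iodo-2-methylprop-2-en-1-ol | OC/C(C)=C/I | starting material
8 | (E)-3-iodo-2-methylprop-2-enal | O=C/C(C)=C/I | intermediate
9 | (E)-1-iodo-2-methylbuta-1,3-diene | C=C/C(C)=C/I | intermediate
10 | (E)-(2-methylbuta-1,3-dien-1-yl)lithium | [Li]/C=C(C)/C=C | intermediate
11 | (E)-chloro(dimethyl)(2-methylbuta-1,3-dien-1-yl)silane | C[Si](C)(Cl)/C=C(C)/C=C | intermediate
12 | {[5,5'-diallyl-3-[(E)-3-methylbut-1-en-1-yl]-2'-(triisopropylsilyloxy)biphenyl-2-yl]oxy}dimethyl[(E)-2-methylbuta-1,3-dien-1-yl]silane | C=CCc1ccc(O[Si](C(C)C)(C(C)C)C(C)C)c(-c2cc(CC=C)cc(/C=C/C(C)C)c2O[Si](C)(C)/C=C(C)/C=C)c1 | intermediate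
13 | (10S,10aR)-2-allyl-4-[5-allyl-2-(triisopropylsilyloxy)phenyl]-6,6,7-trimethyl-10-(propan-2-yl)-6a,9,10,10a-tetrahydro-6H-dibenzo[c,e][1,2]oxasiline; ring C carbons arranged in space as in 16 (the benzylic label reads R only because silicon raises the rank of its neighbour), C6a either configuration | C=CCc1ccc(O[Si](C(C)C)(C(C)C)C(C)C)c(-c2cc(CC=C)cc([C@@H]3C4C(C)=CC[C@H]3C(C)C)c2O[Si]4(C)C)c1 | intermediate
14 | 5,5'-diallyl-3-[(1R,6S)-2-(hydroxydimethylsilyl)-3-methyl-6-(propan-2-yl)cyclohex-3-en-1-yl]-2'-[(triisopropylsilyl)oxy]biphenyl-2-ol, either configuration at the silicon-bearing carbon | C=CCc1ccc(O[Si](C(C)C)(C(C)C)C(C)C)c(-c2cc(CC=C)cc([C@@H]3C([Si](C)(C)O)C(C)=CC[C@H]3C(C)C)c2O)c1 | intermediate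
15 | 5,5'-diallyl-3-[(1S,6S)-3-methyl-6-(propan-2-yl)cyclohex-2-en-1-yl]-2'-[(triisopropylsilyl)oxy]biphenyl-2-ol | C=CCc1ccc(O[Si](C(C)C)(C(C)C)C(C)C)c(-c2cc(CC=C)cc([C@@H]3C=C(C)CC[C@H]3C(C)C)c2O)c1 | intermediate
16 | 5,5'-diallyl-3-[(1S,6S)-3-methyl-6-(propan-2-yl)cyclohex-2-en-1-yl]biphenyl-2,2'-diol | C=CCc1ccc(O)c(-c2cc(CC=C)cc([C@@H]3C=C(C)CC[C@H]3C(C)C)c2O)c1 | target

**Step count and risks**

Total step count: 11. Longest linear sequence: 7 steps (steps 1, 2, 4, 8, 9, 10, 11 from magnolol; the diene arm, steps 5, 6, 7, 8, 9, 10, 11, is equally long).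

Steps most likely to fail:

1. Step 9 (Proposed new method). The cationic rhodium may be tied up by eta-6 binding to the electron-rich arenes or by the terminal allyl alkenes. Turnover on the hindered E-disubstituted alkene may be slow and the facial selectivity low. Rhodium hydrides may also move the allyl double bonds into conjugation. Fallback with known chemistry, setting out from 2 and coming back at 15: acid-catalysed Friedel–Crafts-type ortho-alkylation of the free phenol ring of 2 with purchased (S)-(+)-α-phellandrene (TsOH·H2O cat., CH2Cl2, 0 °C to rt). Protonation of the diene gives the allyl cation, and ring A should attack it at the carbon next to the isopropyl-bearing stereocentre, anti to the isopropyl group. The terpene stereocentre is kept and the new one is set trans to it, as in the known acid-mediated coupling of phenols with phellandrene or menthadienols; only C3 of ring A is open, and the silyl ether ring should not react. This fallback makes no new compound (none F0).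

2. Step 10. The freed ring A phenol may add across the new trisubstituted alkene under acid, or the double bond may migrate before silicon is lost cleanly. Fallback setting out from 13 and coming back at 15: MeLi (THF, −78 °C) opens the oxasiline ring at silicon, and the lithium phenoxide is capped in the same flask with acetic anhydride to give the acetate-capped allyltrimethylsilane F1. With the phenol masked and the silicon free to align with the alkene, CF3CO2H in wet CH2Cl2 at 0 °C should give the transposed acetate F2 in the SE2′ sense. K2CO3 in methanol then removes the acetate to return to 15.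

3. Step 8. Silylation of the doubly flanked ring A phenol may stall, and the Si–Cl and Si–O bonds may hydrolyse during handling, so that the triene never reaches the key step intact. Fallback setting out from 9 (and 6) and coming back at 12: iodine–lithium exchange as in step 7, but quenching with chloro(diethylamino)dimethylsilane, gives the distillable aminosilane F3. Heating F3 with phenol 6 in toluene (60–80 °C) under a slow argon stream transfers the silyl group to oxygen, with the volatile amine as the only co-product and no salt or aqueous work-up; the solution of 12 goes directly into step 9.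

**Further compounds**

F0 | step 9 | none | none
F1 | step 10 | 5,5'-diallyl-3-[(1R,6S)-3-methyl-6-(propan-2-yl)-2-(trimethylsilyl)cyclohex-3-en-1-yl]-2'-(triisopropylsilyloxy)biphenyl-2-yl acetate | C=CCc1ccc(O[Si](C(C)C)(C(C)C)C(C)C)c(-c2cc(CC=C)cc([C@@H]3C([Si](C)(C)C)C(C)=CC[C@H]3C(C)C)c2OC(C)=O)c1
F2 | step 10 | 5,5'-diallyl-3-[(1S,6S)-3-methyl-6-(propan-2-yl)cyclohex-2-en-1-yl]-2'-(triisopropylsilyloxy)biphenyl-2-yl acetate | C=CCc1ccc(O[Si](C(C)C)(C(C)C)C(C)C)c(-c2cc(CC=C)cc([C@@H]3C=C(C)CC[C@H]3C(C)C)c2OC(C)=O)c1
F3 | step 8 | N,N-diethyl-1,1-dimethyl-1-[(E)-2-methylbuta-1,3-dien-1-yl]silanamine | CCN(CC)[Si](C)(C)/C=C(C)/C=C
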